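**Retrosynthetic overview**

- The target is cut at the aryl–C(=O) bond of ring A into 2-prenylresorcinol and the (R)-3-(3,4-dihydroxyphenyl)lactoyl group. The acyl half comes from natural (R)-danshensu, which brings the only stereocentre, as its N-acetylcysteamine thioester.
- The two halves are joined, with all five hydroxyl groups free, by a C-acyltransferase (a Friedel–Crafts acylase of the PhlACB type) in neutral buffer.
- Enabling feature: the 1,3-dihydroxy pattern of ring A, with O on C2' and C4' flanking the prenyl-bearing C3'. C1' is ortho to one oxygen and para to the other, and the mirror plane of 2-prenylresorcinol through C3' and C6' makes C1' and C5' the same carbon, so only one C-acylation product can form. The catechol ring B has no 1,3-diol.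
- 2-Prenylresorcinol comes from resorcinol by bis-MOM protection, lithiation between the two oxygens, prenylation and deprotection.
- No ring is formed in the route: both benzene rings are bought (resorcinol, danshensu).

Key step: step 5

Assumption: (R)-danshensu is used as the free acid; the commercial sodium salt would be acidified and extracted first.

**Step 1**
Reactants: 1 resorcinol (benzene-1,3-diol)
Product: 2 1,3-bis(methoxymethoxy)benzene
Conditions: NaH (2.2 equiv), MOMCl (2.2 equiv), DMF, 0 °C to rt
Reagents that add atoms: chloromethyl methyl ether (MOMCl), COCCl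
Why: Williamson etherification of both phenoxides with the reactive α-chloro ether should give the bis-acetal, which serves as the directing group for the next step.

**Step 2**
Reactants: 2 1,3-bis(methoxymethoxy)benzene; 3 prenyl bromide (1-bromo-3-methylbut-2-ene)
Product: 5 1,3-bis(methoxymethoxy)-2-(3-methylbut-2-en-1-yl)benzene, via 2-lithio-1,3-bis(methoxymethoxy)benzene 4 (not isolated)
Conditions: n-BuLi (1.1 equiv), THF, 0 °C to rt; then CuI (10 mol %), 3, −78 °C to rt
Reagents that add atoms: none
Why: Directed ortho-metalation should place lithium on the carbon between the two cooperating OMOM groups, and copper-catalysed SN2 allylic substitution at the primary carbon of 3 should then give the linear prenyl arene.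

**Step 3**
Reactants: 5 1,3-bis(methoxymethoxy)-2-(3-methylbut-2-en-1-yl)benzene
Product: 6 2-(3-methylbut-2-en-1-yl)benzene-1,3-diol (2-prenylresorcinol)
Conditions: HCl (0.5 M) in MeOH, rt
Reagents that add atoms: none
Why: Acid-catalysed acetal exchange with methanol (MOM cleavage) should free both phenols, and dilute acid at room temperature is mild enough to leave the ortho-prenyl group uncyclised.

**Step 4**
Reactants: 7 (R)-danshensu, (2R)-3-(3,4-dihydroxyphenyl)-2-hydroxypropanoic acid
Product: 8 S-(2-acetamidoethyl) (2R)-3-(3,4-dihydroxyphenyl)-2-hydroxypropanethioate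
Conditions: N-acetylcysteamine (1.5 equiv), EDC·HCl (1.2 equiv), HOBt (0.2 equiv), DMF, 0 °C to rt, argon
Reagents that add atoms: N-acetylcysteamine, CC(=O)NCCS
Why: In this carbodiimide (Steglich-type) thioesterification the thiol should outcompete the phenolic and secondary hydroxyl groups for the activated acyl group, and the (2R) centre taken from 7 has no azlactone path to racemisation.

**Step 5**
Reactants: 6 2-(3-methylbut-2-en-1-yl)benzene-1,3-diol; 8 S-(2-acetamidoethyl) (2R)-3-(3,4-dihydroxyphenyl)-2-hydroxypropanethioate
Product: 9 (2R)-1-[2,4-dihydroxy-3-(3-methylbut-2-en-1-yl)phenyl]-3-(3,4-dihydroxyphenyl)-2-hydroxypropan-1-one (target)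
Conditions: PhlACB-type C-acyltransferase (variant with widened acyl pocket, cell-free extract), 6 (1.5 equiv), 8 (1 equiv), KPi buffer pH 7.5/DMSO 9:1, degassed, N2, 30 °C
Reagents that add atoms: none
Why: Proposed new method: the active-site cysteine of the acyltransferase is expected to take over the (R)-3-(3,4-dihydroxyphenyl)lactoyl group from thioester 8 by transthioesterification and to pass it to the enzyme-bound phenolate of 6 in a Friedel–Crafts-type (Claisen-like) attack of ring carbon C4 on the acyl-enzyme thioester, followed by rearomatisation. The closest known reaction type is the cofactor-free C-acylation of resorcinols with short-chain acyl groups by this enzyme class, with thioester or aryl ester donors in buffer; what goes beyond it is the large α-hydroxy-β-aryl acyl group, for which a variant with a widened acyl pocket (from screening of homologues and mutation of the residues lining the acyl site) is assumed. No ring is closed and no stereocentre is formed: the (R) centre of 8 is a spectator and should pass through at pH 7.5 and 30 °C without enolisation of the thioester or of the product ketone. The step needs C- over O-acylation among five free hydroxyl groups, a single ring position and a single acylation: the enzyme class acylates carbon only and only ortho/para to a 1,3-dihydroxy pair, the mirror symmetry of 6 makes C4 and C6 the same carbon, the catechol ring of 8 lacks a 1,3-diol and should be ignored, and the product is deactivated by its hydrogen-bonded ortho-hydroxy ketone. The neutral aqueous medium leaves the acid-sensitive ortho-prenyl phenol untouched, which a Lewis-acid Friedel–Crafts, Fries or Houben–Hoesch acylation would not.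

**Compound list**

1 | resorcinol (benzene-1,3-diol) | Oc1cccc(O)c1 | starting material
2 | 1,3-bis(methoxymethoxy)benzene | COCOc1cccc(OCOC)c1 | intermediate
3 | prenyl bromide (1-bromo-3-methylbut-2-ene) | CC(C)=CCBr | starting material
4 | 2-lithio-1,3-bis(methoxymethoxy)benzene | [Li]c1c(OCOC)cccc1OCOC | intermediate
5 | 1,3-bis(methoxymethoxy)-2-(3-methylbut-2-en-1-yl)benzene | CC(C)=CCc1c(OCOC)cccc1OCOC | intermediate
6 | 2-(3-methylbut-2-en-1-yl)benzene-1,3-diol (2-prenylresorcinol) | CC(C)=CCc1c(O)cccc1O | intermediate
7 | (R)-danshensu, (2R)-3-(3,4-dihydroxyphenyl)-2-hydroxypropanoic acid | OC(=O)[C@H](O)Cc1ccc(O)c(O)c1 | starting material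
8 | S-(2-acetamidoethyl) (2R)-3-(3,4-dihydroxyphenyl)-2-hydroxypropanethioate | CC(=O)NCCSC(=O)[C@H](O)Cc1ccc(O)c(O)c1 | intermediate
9 | (2R)-1-[2,4-dihydroxy-3-(3-methylbut-2-en-1-yl)phenyl]-3-(3,4-dihydroxyphenyl)-2-hydroxypropan-1-one | CC(C)=CCc1c(O)ccc(C(=O)[C@H](O)Cc2ccc(O)c(O)c2)c1O | target

**Step count and risks**

Total step count: 5. Longest linear sequence: 4 steps (steps 1, 2, 3, 5); the acyl branch is 2 steps (steps 4, 5).

Steps most likely to fail:

1. Step 5 (proposed new method). What may go wrong: the bulky acyl group is not taken up by the active-site cysteine, so that hydrolysis of the thioester outruns C–C bond formation. The fallback uses known chemistry, sets out from 5 and 7 and comes back at 9. Acid 7 is esterified (MeOH, cat. H2SO4) to methyl (2R)-3-(3,4-dihydroxyphenyl)-2-hydroxypropanoate F1. Its three hydroxyl groups are protected (MOMCl, i-Pr2NEt, CH2Cl2) to give methyl (2R)-3-[3,4-bis(methoxymethoxy)phenyl]-2-(methoxymethoxy)propanoate F2. MeNHOMe·HCl with i-PrMgCl (THF, −20 °C) converts this into the Weinreb amide (2R)-3-[3,4-bis(methoxymethoxy)phenyl]-N-methoxy-2-(methoxymethoxy)-N-methylpropanamide F3. Directed ortho-lithiation of 5 (n-BuLi, TMEDA, THF, 0 °C; the two positions ortho to OMOM are equivalent) gives [2,4-bis(methoxymethoxy)-3-(3-methylbut-2-en-1-yl)phenyl]lithium F4. This should add to the amide at −78 °C and, after collapse of the chelated adduct on work-up, give (2R)-1-[2,4-bis(methoxymethoxy)-3-(3-methylbut-2-en-1-yl)phenyl]-3-[3,4-bis(methoxymethoxy)phenyl]-2-(methoxymethoxy)propan-1-one F5. HCl in MeOH (rt to 40 °C) then removes the five MOM groups and gives 9.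

2. Step 4. What may go wrong: the carbodiimide-activated acid acylates the phenolic or secondary hydroxyl groups of a second molecule faster than the thiol, so that oligo-esters form. The fallback sets out from 7 and comes back at 8. The carboxyl group alone is activated by redox condensation (2,2'-dipyridyl disulfide, PPh3, MeCN, rt; Mukaiyama–Corey thioester formation, which tolerates free hydroxyl groups at room temperature) to give S-(pyridin-2-yl) (2R)-3-(3,4-dihydroxyphenyl)-2-hydroxypropanethioate F6. Thiol–thioester exchange with N-acetylcysteamine in the same solvent should then give 8.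

3. Step 3. What may go wrong: acid-promoted addition of the neighbouring phenol to the prenyl double bond (closure to a 2,2-dimethylchroman) or hydration of the alkene while the acetals are cleaved. The fallback sets out from 1 and comes back at 6. The MOM ethers are replaced by SEM ethers, which direct lithiation in the same way but leave with fluoride. Resorcinol 1 with SEMCl/NaH gives 1,3-bis{[2-(trimethylsilyl)ethoxy]methoxy}benzene F7. n-BuLi converts it into (2,6-bis{[2-(trimethylsilyl)ethoxy]methoxy}phenyl)lithium F8. With 3 and catalytic CuI this gives 2-(3-methylbut-2-en-1-yl)-1,3-bis{[2-(trimethylsilyl)ethoxy]methoxy}benzene F9. TBAF in DMPU/THF (60 °C) then frees 6 under non-acidic conditions.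

**Further compounds**

F1 | step 5 | methyl (2R)-3-(3,4-dihydroxyphenyl)-2-hydroxypropanoate | COC(=O)[C@H](O)Cc1ccc(O)c(O)c1
F2 | step 5 | methyl (2R)-3-[3,4-bis(methoxymethoxy)phenyl]-2-(methoxymethoxy)propanoate | COC(=O)[C@H](OCOC)Cc1ccc(OCOC)c(OCOC)c1
F3 | step 5 | (2R)-3-[3,4-bis(methoxymethoxy)phenyl]-N-methoxy-2-(methoxymethoxy)-N-methylpropanamide | CON(C)C(=O)[C@H](OCOC)Cc1ccc(OCOC)c(OCOC)c1
F4 | step 5 | [2,4-bis(methoxymethoxy)-3-(3-methylbut-2-en-1-yl)phenyl]lithium | [Li]c1ccc(OCOC)c(CC=C(C)C)c1OCOC
F5 | step 5 | (2R)-1-[2,4-bis(methoxymethoxy)-3-(3-methylbut-2-en-1-yl)phenyl]-3-[3,4-bis(methoxymethoxy)phenyl]-2-(methoxymethoxy)propan-1-one | CC(C)=CCc1c(OCOC)ccc(C(=O)[C@H](OCOC)Cc2ccc(OCOC)c(OCOC)c2)c1OCOC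
F6 | step 4 | S-(pyridin-2-yl) (2R)-3-(3,4-dihydroxyphenyl)-2-hydroxypropanethioate | O=C(Sc1ccccn1)[C@H](O)Cc1ccc(O)c(O)c1
F7 | step 3 | 1,3-bis{[2-(trimethylsilyl)ethoxy]methoxy}benzene | C[Si](C)(C)CCOCOc1cccc(OCOCC[Si](C)(C)C)c1
F8 | step 3 | (2,6-bis{[2-(trimethylsilyl)ethoxy]methoxy}phenyl)lithium | [Li]c1c(OCOCC[Si](C)(C)C)cccc1OCOCC[Si](C)(C)C
F9 | step 3 | 2-(3-methylbut-2-en-1-yl)-1,3-bis{[2-(trimethylsilyl)ethoxy]methoxy}benzene | CC(C)=CCc1c(OCOCC[Si](C)(C)C)cccc1OCOCC[Si](C)(C)C
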